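(The numbers are those of an exercise, and the outcome is calculated.)

A ratio of two rate constants, the one making target over the one spending it on side product, 4.80 (the selectivity factor), was what I carried through this flask.

    target ⇌ isomer of the product (K1 = 0.22, k1 = 0.13 min⁻¹)
    starting material + target → side product (k2 = 0.025 M⁻¹ min⁻¹)
    starting material + reagent in the reaction phase → target (k3 = 0.12 M⁻¹ min⁻¹)
    reagent in the reaction phase ⇌ reagent in the second phase, rate k4*([reagent in the reaction phase] - [reagent in the second phase]/K4) per volume of the first phase (K4 = 1.1, k4 = 0.10 min⁻¹)
    reagent in the reaction phase ⇌ dormant form (K5 = 1.1, k5 = 2.5 min⁻¹)

starting material 2.0 M; reagent in the second phase 1.05 equiv; time 20 min; volume of the second phase over the first 1.0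

- percent here means starting material units held: one side product counts as two
- in the second phase: reagent in the second phase; everything else is in the first
- charges count per volume of the first phase; a concentration in a rate is the amount of a species over the volume of its own phase; every rate counts per litre of the first phase
- run time (flask): 20 min

* how much target there is at 20 min, in percent of the starting material charged
* part of the starting material charged that has reacted at 20 min

**The crossing.** Starting material enters both steps, so it cancels. I defined S as that factor times reagent in the reaction phase over target. Target and isomer together grow while S stands above 1.

**Fastest rung.** Reagent in the reaction phase and dormant form relax with a half-life of 0.145 min, far shorter than the run, so I kept dormant form at 1.1 times that reagent.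

**Next rung.** Target and isomer relax with a half-life of 0.961 min, shorter than the run, so I gave target 82.0% of their sum.

**Slow rung.** Transfer from the second phase starts at 0.191 M min⁻¹, and with starting material as charged I took reagent in the reaction phase to be lost at 0.340 min⁻¹. Their quotient is 0.562 M. As a rough allowance for the draining second phase I multiplied it by 0.5 and worked with 0.281 M.

**My reckoning.** With the reagent held at that level, the target-making step came in my estimate to 0.980 M in 20 min. I therefore expected conversion of about 49.0% or somewhat more, and target of about 0.804 M (40.2% of the charge) or less, with some going on to side product. On these estimates S ended near 1.68 or higher, above the crossing, so I expected target still to be rising.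

**The forecast.** It gave 28.5% target and 54.5% conversion, on the ground that “Transfer from the second phase is slow”.

**The result.** The flask gave 28.5% target and 54.3% conversion. At 20.0 min it held 0.290 M of reagent in the reaction phase and 0.570 M of target, so S read 2.45, higher than my estimate. In the flask charged with 0.80 M of starting material, the readings at 20.0 min were 0.164 M of that reagent and 0.162 M of target. That makes S 4.85, twice the other flask's, and this dilute flask held 6.17% side product beside 20.3% target.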